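The vessel is closed, stirred and isothermal, and the ligand exchanges step by step, so you compare runs by their charges. The south-west run holds 3.08 equiv of incoming ligand on the starting complex, the north-west run 1.33 equiv, and the flask 2.00 equiv, between them.

| flask | starting complex | incoming ligand | remark | time |
|---|---|---|---|---|
| south-west | 0.013 M | 0.040 M | run made earlier |  |
| north-west | 0.030 M | 0.040 M | run made earlier |  |
| flask | 0.020 M | 0.0400 M |  | 6.0 h |

| run | time / h | complex with two exchanged / % | complex with three exchanged / % |
|---|---|---|---|
| south-west | 0.500 | 6.1 | 24.7 |
| south-west | 0.667 | 6.7 | 21.9 |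
| south-west | 1.00 | 6.3 | 18.2 |
| south-west | 1.50 | 4.9 | 12.8 |
| south-west | 2.50 | 3.2 | 8.2 |
| south-west | 4.00 | 3.0 | 6.2 |
| south-west | 6.00 | 2.8 | 6.2 |
| north-west | 0.833 | 12.0 | 5.1 |
| north-west | 1.50 | 11.9 | 3.3 |
| north-west | 2.50 | 11.3 | 2.2 |
| north-west | 3.00 | 10.7 | 2.2 |
| north-west | 4.00 | 9.2 | 2.0 |
| north-west | 5.00 | 8.8 | 2.4 |
| north-west | 6.00 | 8.6 | 2.6 |

(each reading ± 0.3 percentage points)

- what was read earlier has a scatter of 0.3 percentage points, one standard deviation
- steps under discussion: starting complex + incoming ligand <-> leaving ligand + complex with one exchanged; complex with one exchanged + incoming ligand <-> leaving ligand + complex with two exchanged; complex with two exchanged + incoming ligand <-> leaving ligand + complex with three exchanged; complex with three exchanged + incoming ligand <-> leaving ligand + complex with four exchanged; leaving ligand + starting complex -> side product; incoming ligand -> decomposition product; complex with three exchanged <-> isomer of the product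

Now read the last rows. At 6.00 h, the ratio of the amounts of complex with three exchanged and complex with two exchanged reads 2.21 in south-west and 0.302 in north-west, a factor of 7.32. But you have no points between, so replace the curve by its mean: the steepness, the rise in the natural logarithm of that ratio per equivalent charged, is 1.14 per equivalent.

Check the error this makes. The readings at 4.00 h give 1.29 per equivalent, so the mean is close but not constant. Stepping up from north-west, I reckon a ratio of 0.647 for the flask; this is a ratio, not an amount.

- equivalents of incoming ligand to starting complex, everything else as given, that leave most complex with two exchanged at 6.0 h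
- the amount of complex with two exchanged then, in percent of the starting complex charged
- the amount of complex with two exchanged with the amounts as given

The forecast gives 10.4% as charged, and 10.8% at 1.9 equiv, from “a broad maximum of about 11% near 1.9 equiv”.

The flask gives 8.63% as charged, and 9.20% at 1.60 equiv. Its ratio at 6.00 h is 0.459, so my 0.647 stands too high.

    starting complex + incoming ligand ⇌ leaving ligand + complex with one exchanged (K = 75.8, k = 0.0926 M⁻¹ s⁻¹)
    complex with one exchanged + incoming ligand ⇌ leaving ligand + complex with two exchanged (K = 36.3, k = 0.0544 M⁻¹ s⁻¹)
    complex with two exchanged + incoming ligand ⇌ leaving ligand + complex with three exchanged (K = 17.4, k = 0.464 M⁻¹ s⁻¹)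
    complex with three exchanged + incoming ligand ⇌ leaving ligand + complex with four exchanged (K = 1.20, k = 0.0294 M⁻¹ s⁻¹)
    leaving ligand + starting complex → side product (k = 0.0131 M⁻¹ s⁻¹)
    incoming ligand → decomposition product (k = 6.39 × 10⁻⁷ s⁻¹)
    complex with three exchanged ⇌ isomer of the product (K = 14.1, k = 7.34 × 10⁻⁴ s⁻¹)

Take the neighbouring flask with 0.10 M of incoming ligand, which is 5.00 equiv. The same steepness, 1.14 per equivalent, carried up from north-west gives a ratio of 19.9. That neighbour stands at 12.1, with 6.04% of complex with three exchanged over 0.498% of complex with two exchanged.

The data stem from a simulated flask with made-up constants; noise was put on by code.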